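**Strategy**

Everything rests on disconnecting the bond between the ketone carbonyl carbon (C1 of the dodecadienone chain) and the benzene carbon that sits between the hydroxyl-bearing and the methyl-bearing ring carbons. The neighbouring phenolic oxygen serves as a temporary tether: the (R)-configured β-quaternary acid is first hung on 2-bromo-3-methylphenol as its aryl ester, and bromine–lithium exchange then triggers a 1,3 O-to-C acyl shift (anionic ortho-Fries rearrangement). In one operation this forges the doubly ortho-flanked aryl–carbonyl bond, with regiochemistry fixed by the bromine, and unveils the free phenol without any protecting group. The quaternary stereocentre is set earlier by iridium-catalysed asymmetric allylic alkylation of farnesyl methyl carbonate with dimethyl malonate.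

Key step: step 5

Remark on the chemistry: in step 2 the ligand enantiomer is chosen to deliver the malonate to the Si face of C3 of the farnesyl unit (priorities C2 > C4 > CH3).

**Route**

Step 1
Reactants: 1 (2E,6E)-farnesol
Product: 2 methyl (2E,6E)-3,7,11-trimethyldodeca-2,6,10-trien-1-yl carbonate
Conditions: ClCO2Me, pyridine, CH2Cl2, 0 °C → 23 °C
Reagents that add atoms: methyl chloroformate, COC(=O)Cl
Why: O-acylation of the primary allylic alcohol with a chloroformate (carbonate formation) should proceed cleanly under base and leaves both trisubstituted alkene geometries untouched.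

Step 2
Reactants: 2 methyl (2E,6E)-3,7,11-trimethyldodeca-2,6,10-trien-1-yl carbonate; 3 dimethyl malonate
Product: 4 dimethyl 2-[(3S,6E)-3,7,11-trimethyldodeca-1,6,10-trien-3-yl]propanedioate
Conditions: [Ir(cod)Cl]2 (2 mol %), N-aryl BINOL phosphoramidite (4 mol %, enantiomer selected for the configuration of 4), TBD (10 mol %), THF; then 2, 3 (2 equiv), NaN(SiMe3)2 (2 equiv), ZnI2 (2 equiv), THF, 23 °C
Reagents that add atoms: none
Why: Branched-selective iridium-catalysed asymmetric allylic alkylation (Tsuji–Trost type): ionisation gives an allyl–iridium complex in which the E geometry fixes the positions of methyl and homogeranyl, and the zinc malonate should attack the disubstituted terminus C3 on the Si face selected by the phosphoramidite, setting the quaternary stereocentre as (S)-4, which is the spatial arrangement of (R) in the target.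

Step 3
Reactants: 4 dimethyl 2-[(3S,6E)-3,7,11-trimethyldodeca-1,6,10-trien-3-yl]propanedioate
Product: 6 (3R,6E)-3-ethenyl-3,7,11-trimethyldodeca-6,10-dienoic acid, via malonic diacid 5 (not isolated)
Conditions: KOH, EtOH/H2O, 80 °C; aq. KHSO4 (pH 3), extraction; crude 5, Cu2O (cat.), MeCN, 80 °C
Reagents that add atoms: potassium hydroxide, [K+].[OH-]
Why: Saponification of the malonate followed by decarboxylation of the malonic acid (endgame of the malonic ester synthesis) should give the monoacid; the quaternary centre has no acidic hydrogen, so the change of descriptor from S to R reflects only the changed CIP priorities.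

Step 4
Reactants: 6 (3R,6E)-3-ethenyl-3,7,11-trimethyldodeca-6,10-dienoic acid; 7 2-bromo-3-methylphenol
Product: 8 2-bromo-3-methylphenyl (3R,6E)-3-ethenyl-3,7,11-trimethyldodeca-6,10-dienoate
Conditions: DCC, DMAP (cat.), CH2Cl2, 0 °C → 23 °C
Reagents that add atoms: none
Why: Steglich esterification through the acylpyridinium intermediate should acylate the phenol under neutral conditions that spare the acid-sensitive polyene.

Step 5
Reactants: 8 2-bromo-3-methylphenyl (3R,6E)-3-ethenyl-3,7,11-trimethyldodeca-6,10-dienoate
Product: 11 (3R,6E)-3-ethenyl-1-(2-hydroxy-6-methylphenyl)-3,7,11-trimethyldodeca-6,10-dien-1-one, via aryllithium 9 (not isolated), via lithium phenoxide 10 (not isolated)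
Conditions: s-BuLi (1.1 equiv), THF/Et2O/pentane, −95 °C → 0 °C; sat. aq. NH4Cl
Reagents that add atoms: none
Why: s-BuLi should exchange the aryl bromine of 8 faster than it adds to the ester, giving aryllithium 9, whose carbanion attacks the adjacent ester carbonyl through a transient four-membered lithium alkoxide (4-exo-trig attack, not retained in the product) that collapses by C–O cleavage to the ketone phenoxide 10. The closest known reaction type is the halogen–metal-exchange-initiated anionic ortho-Fries rearrangement (1,3 O-to-C acyl migration) of ortho-bromoaryl esters. No ring is closed in the product and no stereocentre is formed; the quaternary C3 bears no acidic hydrogen and is carried through unchanged. The step needs chemoselectivity for exchange over carbonyl addition and α-deprotonation, which the low temperature, the bulky s-BuLi and the β-quaternary centre shielding the carbonyl from intermolecular attack should secure, and it needs regioselectivity, which the position of the bromine between the oxygen-bearing and methyl-bearing ring carbons dictates. The lithium chelate between phenoxide and ketone in 10 should protect the product from further addition until work-up.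

**Compound list**

1 | (2E,6E)-farnesol, (2E,6E)-3,7,11-trimethyldodeca-2,6,10-trien-1-ol | OC/C=C(\C)CC/C=C(\C)CCC=C(C)C | starting material
2 | methyl (2E,6E)-3,7,11-trimethyldodeca-2,6,10-trien-1-yl carbonate | COC(=O)OC/C=C(\C)CC/C=C(\C)CCC=C(C)C | intermediate
3 | dimethyl malonate | COC(=O)CC(=O)OC | starting material
4 | dimethyl 2-[(3S,6E)-3,7,11-trimethyldodeca-1,6,10-trien-3-yl]propanedioate | C=C[C@](C)(CC/C=C(\C)CCC=C(C)C)C(C(=O)OC)C(=O)OC | intermediate
5 | 2-[(3S,6E)-3,7,11-trimethyldodeca-1,6,10-trien-3-yl]propanedioic acid (malonic diacid) | C=C[C@](C)(CC/C=C(\C)CCC=C(C)C)C(C(=O)O)C(=O)O | intermediate (not isolated)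
6 | (3R,6E)-3-ethenyl-3,7,11-trimethyldodeca-6,10-dienoic acid | C=C[C@](C)(CC/C=C(\C)CCC=C(C)C)CC(=O)O | intermediate
7 | 2-bromo-3-methylphenol | Cc1cccc(O)c1Br | starting material
8 | 2-bromo-3-methylphenyl (3R,6E)-3-ethenyl-3,7,11-trimethyldodeca-6,10-dienoate | C=C[C@](C)(CC/C=C(\C)CCC=C(C)C)CC(=O)Oc1cccc(C)c1Br | intermediate
9 | 2-lithio-3-methylphenyl (3R,6E)-3-ethenyl-3,7,11-trimethyldodeca-6,10-dienoate (aryllithium) | C=C[C@](C)(CC/C=C(\C)CCC=C(C)C)CC(=O)Oc1cccc(C)c1[Li] | intermediate (not isolated)
10 | lithium 2-[(3R,6E)-3-ethenyl-3,7,11-trimethyldodeca-6,10-dienoyl]-3-methylphenoxide | C=C[C@](C)(CC/C=C(\C)CCC=C(C)C)CC(=O)c1c(C)cccc1O[Li] | intermediate (not isolated)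
11 | (3R,6E)-3-ethenyl-1-(2-hydroxy-6-methylphenyl)-3,7,11-trimethyldodeca-6,10-dien-1-one | C=C[C@](C)(CC/C=C(\C)CCC=C(C)C)CC(=O)c1c(C)cccc1O | target

**Step count**

Total steps: 5. Longest linear sequence: 5 steps (1 → 2 → 4 → 6 → 8 → 11); compounds 3 and 7 are bought.

**Steps most likely to fail**

Step 5. The alkyllithium may add to the ester carbonyl, or the ester may be deprotonated at its α-carbon and lose the phenoxide as a ketene, before bromine–lithium exchange and acyl migration are complete. The fallback makes the same bond intermolecularly; it sets out from acid 6 and phenol 7 and comes back at target 11. Acid 6 would be converted (carbonyldiimidazole, then HN(OMe)Me·HCl) into the Weinreb amide (3R,6E)-3-ethenyl-N-methoxy-N,3,7,11-tetramethyldodeca-6,10-dienamide F1. Phenol 7 would be protected (chloromethyl methyl ether, i-Pr2NEt) as 2-bromo-1-(methoxymethoxy)-3-methylbenzene F2. Exchange of F2 with n-BuLi in THF at −78 °C should give [2-(methoxymethoxy)-6-methylphenyl]lithium F3, which should add once to F1 to give (3R,6E)-3-ethenyl-1-[2-(methoxymethoxy)-6-methylphenyl]-3,7,11-trimethyldodeca-6,10-dien-1-one F4. Mild acetal exchange (pyridinium p-toluenesulfonate, MeOH, 50 °C) should then release 11.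

Step 2. Attack at the unsubstituted allyl terminus (linear product) may compete, and facial discrimination may be weak for a terminus that carries two alkyl groups. The fallback sets the stereocentre by copper-catalysed SN2'-selective allylic substitution; it sets out from 1 and comes back at acid 6. Farnesol 1 would be phosphorylated (ClP(O)(OEt)2, pyridine, DMAP) to diethyl (2E,6E)-3,7,11-trimethyldodeca-2,6,10-trien-1-yl phosphate F5. Substitution with i-Bu2Al–C≡C–SiMe3 (from trimethylsilylacetylene and i-Bu2AlH with catalytic Et3N), CuCl2·2H2O and a chiral sulfonate-bearing imidazolinium carbene precursor of the appropriate antipode should give trimethyl[(3S,6E)-3-ethenyl-3,7,11-trimethyldodeca-6,10-dien-1-yn-1-yl]silane F6. Desilylation (K2CO3, MeOH) should give (3S,6E)-3-ethenyl-3,7,11-trimethyldodeca-6,10-dien-1-yne F7. Hydroboration of the terminal alkyne with disiamylborane and oxidation (NaOH, H2O2) should give (3R,6E)-3-ethenyl-3,7,11-trimethyldodeca-6,10-dienal F8. Pinnick oxidation (NaClO2, NaH2PO4, 2-methyl-2-butene, t-BuOH/H2O) should then give 6.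

Step 3. Saponification of the second, neopentyl-like ester may stall, and the tert-alkyl-substituted malonic acid may lose CO2 only slowly. The fallback removes one ester group first by nucleophilic demethylation; it sets out from diester 4 and comes back at acid 6. Krapcho dealkoxycarbonylation (LiCl, H2O, DMSO, 150 °C) should give methyl (3R,6E)-3-ethenyl-3,7,11-trimethyldodeca-6,10-dienoate F9, and saponification of this unhindered monoester (LiOH, THF/MeOH/H2O) should give 6.

Further compounds
F1 | step 5 | (3R,6E)-3-ethenyl-N-methoxy-N,3,7,11-tetramethyldodeca-6,10-dienamide | C=C[C@](C)(CC/C=C(\C)CCC=C(C)C)CC(=O)N(C)OC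
F2 | step 5 | 2-bromo-1-(methoxymethoxy)-3-methylbenzene | COCOc1cccc(C)c1Br
F3 | step 5 | [2-(methoxymethoxy)-6-methylphenyl]lithium | COCOc1cccc(C)c1[Li]
F4 | step 5 | (3R,6E)-3-ethenyl-1-[2-(methoxymethoxy)-6-methylphenyl]-3,7,11-trimethyldodeca-6,10-dien-1-one | C=C[C@](C)(CC/C=C(\C)CCC=C(C)C)CC(=O)c1c(C)cccc1OCOC
F5 | step 2 | diethyl (2E,6E)-3,7,11-trimethyldodeca-2,6,10-trien-1-yl phosphate | CCOP(=O)(OCC)OC/C=C(\C)CC/C=C(\C)CCC=C(C)C
F6 | step 2 | trimethyl[(3S,6E)-3-ethenyl-3,7,11-trimethyldodeca-6,10-dien-1-yn-1-yl]silane | C=C[C@](C)(CC/C=C(\C)CCC=C(C)C)C#C[Si](C)(C)C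
F7 | step 2 | (3S,6E)-3-ethenyl-3,7,11-trimethyldodeca-6,10-dien-1-yne | C=C[C@](C)(CC/C=C(\C)CCC=C(C)C)C#C
F8 | step 2 | (3R,6E)-3-ethenyl-3,7,11-trimethyldodeca-6,10-dienal | C=C[C@](C)(CC/C=C(\C)CCC=C(C)C)CC=O
F9 | step 3 | methyl (3R,6E)-3-ethenyl-3,7,11-trimethyldodeca-6,10-dienoate | C=C[C@](C)(CC/C=C(\C)CCC=C(C)C)CC(=O)OC
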